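**Plan**

- Side-chain carbons are numbered C1' to C33' outward from C2 of the chroman (ring A aromatic, ring B the pyran). Cuts: C14'–C15' (allylic CH2 to the vinylic CH of the 15',16' E-alkene), then C2'–C3' in the same sense, C21'–C22' (allyl–alkyne) in the left half, and O1–C2 of ring B.
- Enabling feature: C14' is homoallylic to the 11',12' alkene, so C13'=C14' can be carried as the vinyl end of a terminal 1,3-diene that 9-BBN hydroborates only at C14'. C15' is the CH of a C(Me)=CH unit, the retron of syn-methylalumination of a terminal alkyne, hence an E-alkenyl iodide. One-pot hydroboration and sp3–sp2 coupling joins a C24 and a C29 half.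
- Forward order: ring B is closed first on the dimethylhydroquinone ring A (enantioselective Wacker cyclisation to a 2-vinylchroman). C3'–C14' is attached by a first B-alkyl Suzuki coupling with a C15 iodotetraene. The left half comes from a farnesol-derived C15 ynol and a C9 iodo bromide (copper-mediated alkyne allylation, trans-reduction). The halves are joined at C14'–C15', and the phenol is unmasked last.
- Stereochemistry: C24' (S) comes from Sharpless epoxidation of (2E,6E)-farnesol with L-(+)-diethyl tartrate, its C–O bond never being broken. C2 (S) comes from the chiral bis(oxazoline)–palladium Wacker closure. The E-trisubstituted alkenes come from the terpenoid starting materials or from zirconium-catalysed syn-carboalumination, and the 22',23' E-alkene from hydroxyl-directed trans-hydroalumination.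

Key step: step 19

Remark: the facial sense of the BOXAX–palladium cyclisation is assumed to mirror that which serves the natural 2R tocopherol series with the (S,S)-ligand, hence the (R,R)-ligand for the 2S target; the 2-vinylchroman is named R only because vinyl outranks C3.
Remark: (2E,6E)-farnesol and (E)-geranylacetone are taken as the commercial single isomers.

**Route**

Step 1
Reactants: 1 (2E,6E)-farnesol
Product: 2 (2S,3S)-2,3-epoxyfarnesol
Conditions: Ti(OiPr)4 (5 mol %), L-(+)-diethyl tartrate (6 mol %), t-BuOOH, 4 Å sieves, CH2Cl2, −20 °C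
Reagents that add atoms: tert-butyl hydroperoxide CC(C)(C)OO
Why: Sharpless asymmetric epoxidation is chemoselective for the allylic-alcohol alkene and, with L-(+)-tartrate on an E-allylic alcohol, should give the (2S,3S)-epoxide, which fixes the oxygen-bearing centre that becomes C24'.

Step 2
Reactants: 2 (2S,3S)-2,3-epoxyfarnesol
Product: 3 (2R,3S,6E)-1-chloro-2,3-epoxy-3,7,11-trimethyldodeca-6,10-diene
Conditions: PPh3, CCl4, NaHCO3, reflux
Reagents that add atoms: carbon tetrachloride ClC(Cl)(Cl)Cl
Why: Appel chlorination of the primary alcohol proceeds by SN2 at CH2 under buffered conditions and leaves the epoxide and both stereocentres untouched.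

Step 3
Reactants: 3 (2R,3S,6E)-1-chloro-2,3-epoxy-3,7,11-trimethyldodeca-6,10-diene
Product: 5 (3S,6E)-3,7,11-trimethyldodeca-6,10-dien-1-yn-3-ol, via chlorovinyl carbinol 4 (not isolated)
Conditions: LiN(iPr)2 (3.5 equiv), THF, −40 °C to rt
Reagents that add atoms: none
Why: Base-induced double elimination of a 2,3-epoxy chloride: deprotonation at CH2Cl opens the epoxide by β-elimination and loss of HCl from the chloroalkene gives the terminal alkyne, the tertiary C–O bond and thus the S configuration being retained.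

Step 4
Reactants: 6 6-methylhept-5-en-2-one
Product: 8 6-methylhept-5-en-1-yne, via enol phosphate 7 (not isolated)
Conditions: LiN(iPr)2, THF, −78 °C; ClP(O)(OEt)2, −78 °C to rt; then LiN(iPr)2 (2.3 equiv), −78 °C to rt
Reagents that add atoms: none
Why: Negishi conversion of a methyl ketone into a terminal alkyne: the kinetic methyl enolate is trapped as the enol phosphate, which eliminates under excess amide base.

Step 5
Reactants: 8 6-methylhept-5-en-1-yne
Product: 10 (1E)-1-iodo-2,6-dimethylhepta-1,5-diene, via alkenylalane 9 (not isolated)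
Conditions: Me3Al (2 equiv), Cp2ZrCl2 (20 mol %), CH2Cl2, rt; then I2, THF, −30 to 0 °C
Reagents that add atoms: trimethylaluminium C[Al](C)C; iodine II
Why: Negishi zirconium-catalysed carboalumination adds methyl and aluminium syn across the alkyne with aluminium at the terminus, and iodinolysis with retention should give the E-alkenyl iodide while the trisubstituted alkene stays inert.

Step 6
Reactants: 10 (1E)-1-iodo-2,6-dimethylhepta-1,5-diene
Product: 11 (2E,6E)-7-iodo-2,6-dimethylhepta-2,6-dien-1-ol
Conditions: SeO2 (0.3 equiv), t-BuOOH (3 equiv), salicylic acid (10 mol %), CH2Cl2, 0 °C to rt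
Reagents that add atoms: selenium dioxide O=[Se]=O (oxygen transfer, turned over by tert-butyl hydroperoxide CC(C)(C)OO)
Why: SeO2/t-BuOOH allylic oxidation (ene reaction, then [2,3]-sigmatropic shift) should attack the electron-rich terminal isopropylidene group at its E-methyl and give the E-allylic alcohol, the iodoalkene being deactivated.

Step 7
Reactants: 11 (2E,6E)-7-iodo-2,6-dimethylhepta-2,6-dien-1-ol
Product: 12 (1E,5E)-7-bromo-1-iodo-2,6-dimethylhepta-1,5-diene
Conditions: CBr4, PPh3, CH2Cl2, 0 °C
Reagents that add atoms: carbon tetrabromide BrC(Br)(Br)Br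
Why: Appel bromination of the primary allylic alcohol by SN2 keeps the alkene position and its E geometry.

Step 8
Reactants: 5 (3S,6E)-3,7,11-trimethyldodeca-6,10-dien-1-yn-3-ol; 12 (1E,5E)-7-bromo-1-iodo-2,6-dimethylhepta-1,5-diene
Product: 13 (1E,5E,10S,13E)-1-iodo-2,6,10,14,18-pentamethylnonadeca-1,5,13,17-tetraen-8-yn-10-ol
Conditions: CuI (20 mol %), K2CO3, n-Bu4NBr (10 mol %), DMF, rt
Reagents that add atoms: none
Why: Copper acetylide alkylation of the terminal alkyne by the primary allylic bromide (SN2 at CH2Br, allyl geometry retained) forms the C21'–C22' bond of the 1,4-enyne; the free tertiary alcohol and the alkenyl iodide should be tolerated at rt.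

Step 9
Reactants: 13 (1E,5E,10S,13E)-1-iodo-2,6,10,14,18-pentamethylnonadeca-1,5,13,17-tetraen-8-yn-10-ol
Product: 14 (1E,5E,8E,10S,13E)-1-iodo-2,6,10,14,18-pentamethylnonadeca-1,5,8,13,17-pentaen-10-ol
Conditions: NaAlH2(OCH2CH2OMe)2 (3 equiv), THF, 0 °C to rt; aq sodium potassium tartrate
Reagents that add atoms: none
Why: Alkoxide-directed trans-hydroalumination of the propargylic alcohol and protonolysis should give the E-allylic alcohol (22',23' alkene) without touching the isolated alkenes or, at this temperature, the alkenyl iodide.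

Step 10
Reactants: 15 2,3-dimethylbenzene-1,4-diol; 16 but-3-en-2-one
Product: 17 rac-2-methoxy-2,7,8-trimethylchroman-6-ol
Conditions: HC(OMe)3, H2SO4 (cat.), MeOH, 0 °C to rt
Reagents that add atoms: methanol CO (methoxy group; trimethyl orthoformate COC(OC)OC, the water scavenger, can deliver the same group)
Why: Acid-catalysed Friedel–Crafts conjugate alkylation of the hydroquinone by the enone and ketalisation by the neighbouring phenol should give the cyclic methyl ketal, as precedented for trimethylhydroquinone; the two free ring positions are equivalent, so one regioisomer is expected.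

Step 11
Reactants: 17 rac-2-methoxy-2,7,8-trimethylchroman-6-ol
Product: 19 4-[2-hydroxy-3,4-dimethyl-5-(triisopropylsilyloxy)phenyl]butan-2-one, via silyl ketal 18 (not isolated)
Conditions: i-Pr3SiCl, imidazole, DMF, rt; then 1 M HCl, THF, rt
Reagents that add atoms: triisopropylsilyl chloride CC(C)[Si](Cl)(C(C)C)C(C)C; water O
Why: Silylation of the only free phenol and acid hydrolysis of the mixed ketal unmask the methyl ketone and the ortho phenol (in equilibrium with the cyclic hemiketal), the aryl silyl ether being stable to dilute acid.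

Step 12
Reactants: 19 4-[2-hydroxy-3,4-dimethyl-5-(triisopropylsilyloxy)phenyl]butan-2-one
Product: 20 2,3-dimethyl-6-(3-methylpent-3-en-1-yl)-4-(triisopropylsilyloxy)phenol (E/Z mixture)
Conditions: EtPPh3Br (3 equiv), NaN(SiMe3)2 (3 equiv), THF, 0 °C to reflux
Reagents that add atoms: ethyltriphenylphosphonium bromide CC[P+](c1ccccc1)(c1ccccc1)c1ccccc1.[Br-]
Why: Wittig ethylidenation of the ketone tautomer (the phenol is carried as its phenoxide) gives a trisubstituted alkene that cannot act as a Michael acceptor toward the phenoxide; both geometric isomers should lead to the same vinylchroman in the next step.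

Step 13
Reactants: 20 2,3-dimethyl-6-(3-methylpent-3-en-1-yl)-4-(triisopropylsilyloxy)phenol (E/Z mixture)
Product: 21 (2R)-2-ethenyl-2,7,8-trimethyl-6-(triisopropylsilyloxy)chroman
Conditions: Pd(OCOCF3)2 (10 mol %), (R,R)-Bn-BOXAX (20 mol %), p-benzoquinone (4 equiv), MeOH, 60 °C
Reagents that add atoms: none
Why: Enantioselective Wacker-type oxidative cyclisation: 6-exo oxypalladation of the alkene by the phenol on the divalent palladium–bis(oxazoline) complex sets the quaternary C2 under ligand control of the alkene face, β-hydride elimination toward the methyl group releases the vinyl group, and benzoquinone reoxidises zerovalent palladium.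

Step 14
Reactants: 22 (5E)-6,10-dimethylundeca-5,9-dien-2-one
Product: 24 (5E)-6,10-dimethylundeca-5,9-dien-1-yne, via enol phosphate 23 (not isolated)
Conditions: LiN(iPr)2, THF, −78 °C; ClP(O)(OEt)2, −78 °C to rt; then LiN(iPr)2 (2.3 equiv), −78 °C to rt
Reagents that add atoms: none
Why: Negishi methyl ketone to alkyne conversion as in step 4, by way of the kinetic enol phosphate and its elimination.

Step 15
Reactants: 24 (5E)-6,10-dimethylundeca-5,9-dien-1-yne
Product: 26 (1E,5E)-1-iodo-2,6,10-trimethylundeca-1,5,9-triene, via alkenylalane 25 (not isolated)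
Conditions: Me3Al (2 equiv), Cp2ZrCl2 (20 mol %), CH2Cl2, rt; then I2, THF, −30 to 0 °C
Reagents that add atoms: trimethylaluminium C[Al](C)C; iodine II
Why: Negishi zirconium-catalysed syn-carboalumination and iodinolysis with retention, as in step 5, should give the E-alkenyl iodide that later becomes the 3',4' alkene.

Step 16
Reactants: 26 (1E,5E)-1-iodo-2,6,10-trimethylundeca-1,5,9-triene
Product: 28 (2E,6E,10E)-11-iodo-2,6,10-trimethylundeca-2,6,10-trienal, via allylic alcohol 27 (not isolated)
Conditions: SeO2 (0.3 equiv), t-BuOOH, salicylic acid (cat.), CH2Cl2, 0 °C to rt; then MnO2, CH2Cl2, rt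
Reagents that add atoms: selenium dioxide O=[Se]=O (oxygen transfer, turned over by tert-butyl hydroperoxide CC(C)(C)OO)
Why: SeO2/t-BuOOH allylic oxidation at the E-methyl of the terminal isopropylidene group, then MnO2 oxidation of the crude allylic alcohol (which also brings together any enal already formed), should give the E-2-methyl enal.

Step 17
Reactants: 28 (2E,6E,10E)-11-iodo-2,6,10-trimethylundeca-2,6,10-trienal
Product: 29 (1E,5E,9E)-1-iodo-2,6,10-trimethyldodeca-1,5,9,11-tetraene
Conditions: Ph3PCH3Br, NaN(SiMe3)2, THF, 0 °C; then 28, −78 to 0 °C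
Reagents that add atoms: methyltriphenylphosphonium bromide C[P+](c1ccccc1)(c1ccccc1)c1ccccc1.[Br-]
Why: Wittig methylenation of the enal gives the terminal 1,3-diene with the E-trisubstituted alkene unchanged; the added carbon becomes C14'.

Step 18
Reactants: 21 (2R)-2-ethenyl-2,7,8-trimethyl-6-(triisopropylsilyloxy)chroman; 29 (1E,5E,9E)-1-iodo-2,6,10-trimethyldodeca-1,5,9,11-tetraene
Product: 31 (2S)-2,7,8-trimethyl-2-[(3E,7E,11E)-4,8,12-trimethyltetradeca-3,7,11,13-tetraen-1-yl]-6-(triisopropylsilyloxy)chroman, via alkylborane 30 (not isolated)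
Conditions: 9-BBN (1.3 equiv), THF, rt to 50 °C; aq Cs2CO3; then 29, PdCl2(dppf) (5 mol %), AsPh3 (5 mol %), DMF, rt
Reagents that add atoms: none
Why: B-alkyl Suzuki–Miyaura coupling: anti-Markovnikov hydroboration of the vinyl group and stereoretentive coupling with the E-alkenyl iodide form C2'–C3'; aqueous base destroys excess 9-BBN before the diene-bearing iodide is added, and C2 is not involved.

Step 19
Reactants: 31 (2S)-2,7,8-trimethyl-2-[(3E,7E,11E)-4,8,12-trimethyltetradeca-3,7,11,13-tetraen-1-yl]-6-(triisopropylsilyloxy)chroman; 14 (1E,5E,8E,10S,13E)-1-iodo-2,6,10,14,18-pentamethylnonadeca-1,5,8,13,17-pentaen-10-ol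
Product: 33 6-O-triisopropylsilyl ether of the target, via alkylborane 32 (not isolated)
Conditions: 9-BBN (1.05 equiv), THF, 0 °C to rt; aq Cs2CO3 (3 equiv); then 14, PdCl2(dppf) (10 mol %), AsPh3 (10 mol %), DMF, rt, degassed
Reagents that add atoms: none
Why: 9-BBN adds H–B syn and anti-Markovnikov to the monosubstituted vinyl end of the 1,3-diene of 31, placing boron on C14' and giving the homoallylic B-alkyl-9-BBN 32; base converts it into the borate, zerovalent palladium inserts into the C–I bond of 14, the primary alkyl group passes from boron to palladium, and reductive elimination forms the C14'–C15' bond. The closest known reaction type is the B-alkyl Suzuki–Miyaura coupling of alkenyl iodides with 9-BBN adducts of terminal alkenes, together with the 9-BBN monohydroboration of terminal 1,3-dienes to homoallylic boranes. No ring is closed and no stereocentre is formed; C2 and C24' are remote and untouched. The E geometry of the 15',16' alkene is carried over from the iodide, because oxidative addition and reductive elimination at sp2 carbon proceed with retention. The step needs site-selective hydroboration, secured by the bulk of 9-BBN, which should react with the unhindered CH=CH2 but not with the trisubstituted alkenes (the alkene left from the diene is itself trisubstituted), and it needs coupling to outrun β-hydride elimination, for which the wide-bite-angle dppf ligand is chosen. Excess borane is destroyed by the aqueous base before 14 is added, so the free tertiary allylic alcohol and the skipped diene of 14 meet only carbonate at rt.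

Step 20
Reactants: 33 6-O-triisopropylsilyl ether of the target
Product: 34 target, (2S)-2-[(3E,7E,11E,15E,19E,22E,24S,27E)-24-hydroxy-4,8,12,16,20,24,28,32-octamethyltritriaconta-3,7,11,15,19,22,27,31-octaen-1-yl]-2,7,8-trimethylchroman-6-ol
Conditions: Bu4NF (1.1 equiv), THF, 0 °C, under argon
Reagents that add atoms: none
Why: Fluoride cleavage of the aryl silyl ether should free the phenol without affecting the tertiary allylic alcohol, the skipped diene or any stereocentre; air is excluded because the chromanol is oxidation-prone.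

**Compound list**

1 | (2E,6E)-farnesol, (2E,6E)-3,7,11-trimethyldodeca-2,6,10-trien-1-ol | CC(C)=CCC/C(C)=C/CC/C(C)=C/CO | starting material
2 | (2S,3S)-2,3-epoxyfarnesol, (2S,3S,6E)-2,3-epoxy-3,7,11-trimethyldodeca-6,10-dien-1-ol | CC(C)=CCC/C(C)=C/CC[C@]1(C)O[C@H]1CO | intermediate
3 | (2R,3S,6E)-1-chloro-2,3-epoxy-3,7,11-trimethyldodeca-6,10-diene (chloride of 2, same spatial arrangement) | CC(C)=CCC/C(C)=C/CC[C@]1(C)O[C@H]1CCl | intermediate
4 | (3S,6E)-1-chloro-3,7,11-trimethyldodeca-1,6,10-trien-3-ol, present as its lithium alkoxide, chloroalkene geometry undefined | CC(C)=CCC/C(C)=C/CC[C@](C)(O)C=CCl | intermediate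
5 | (3S,6E)-3,7,11-trimethyldodeca-6,10-dien-1-yn-3-ol | CC(C)=CCC/C(C)=C/CC[C@](C)(O)C#C | intermediate
6 | 6-methylhept-5-en-2-one | CC(=O)CCC=C(C)C | starting material
7 | diethyl 6-methylhepta-1,5-dien-2-yl phosphate | C=C(OP(=O)(OCC)OCC)CCC=C(C)C | intermediate
8 | 6-methylhept-5-en-1-yne | C#CCCC=C(C)C | intermediate
9 | [(1E)-2,6-dimethylhepta-1,5-dien-1-yl]dimethylalane | C[Al](C)/C=C(\C)CCC=C(C)C | intermediate
10 | (1E)-1-iodo-2,6-dimethylhepta-1,5-diene | I/C=C(\C)CCC=C(C)C | intermediate
11 | (2E,6E)-7-iodo-2,6-dimethylhepta-2,6-dien-1-ol | I/C=C(\C)CC/C=C(\C)CO | intermediate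
12 | (1E,5E)-7-bromo-1-iodo-2,6-dimethylhepta-1,5-diene | I/C=C(\C)CC/C=C(\C)CBr | intermediate
13 | (1E,5E,10S,13E)-1-iodo-2,6,10,14,18-pentamethylnonadeca-1,5,13,17-tetraen-8-yn-10-ol | CC(C)=CCC/C(C)=C/CC[C@](C)(O)C#CC/C(C)=C/CC/C(C)=C/I | intermediate
14 | (1E,5E,8E,10S,13E)-1-iodo-2,6,10,14,18-pentamethylnonadeca-1,5,8,13,17-pentaen-10-ol | CC(C)=CCC/C(C)=C/CC[C@](C)(O)/C=C/C/C(C)=C/CC/C(C)=C/I | intermediate
15 | 2,3-dimethylbenzene-1,4-diol | Cc1c(C)c(O)ccc1O | starting material
16 | but-3-en-2-one (methyl vinyl ketone) | CC(=O)C=C | starting material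
17 | rac-2-methoxy-2,7,8-trimethylchroman-6-ol | COC1(C)CCc2cc(O)c(C)c(C)c2O1 | intermediate
18 | rac-2-methoxy-2,7,8-trimethyl-6-(triisopropylsilyloxy)chroman | COC1(C)CCc2cc(O[Si](C(C)C)(C(C)C)C(C)C)c(C)c(C)c2O1 | intermediate
19 | 4-[2-hydroxy-3,4-dimethyl-5-(triisopropylsilyloxy)phenyl]butan-2-one (in equilibrium with its cyclic hemiketal) | CC(=O)CCc1cc(O[Si](C(C)C)(C(C)C)C(C)C)c(C)c(C)c1O | intermediate
20 | 2,3-dimethyl-6-(3-methylpent-3-en-1-yl)-4-(triisopropylsilyloxy)phenol, E/Z mixture | CC=C(C)CCc1cc(O[Si](C(C)C)(C(C)C)C(C)C)c(C)c(C)c1O | intermediate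
21 | (2R)-2-ethenyl-2,7,8-trimethyl-6-(triisopropylsilyloxy)chroman | C=C[C@@]1(C)CCc2cc(O[Si](C(C)C)(C(C)C)C(C)C)c(C)c(C)c2O1 | intermediate
22 | (5E)-6,10-dimethylundeca-5,9-dien-2-one, (E)-geranylacetone | CC(=O)CC/C=C(\C)CCC=C(C)C | starting material
23 | diethyl (5E)-6,10-dimethylundeca-1,5,9-trien-2-yl phosphate | C=C(OP(=O)(OCC)OCC)CC/C=C(\C)CCC=C(C)C | intermediate
24 | (5E)-6,10-dimethylundeca-5,9-dien-1-yne | C#CCC/C=C(\C)CCC=C(C)C | intermediate
25 | dimethyl[(1E,5E)-2,6,10-trimethylundeca-1,5,9-trien-1-yl]alane | C[Al](C)/C=C(\C)CC/C=C(\C)CCC=C(C)C | intermediate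
26 | (1E,5E)-1-iodo-2,6,10-trimethylundeca-1,5,9-triene | I/C=C(\C)CC/C=C(\C)CCC=C(C)C | intermediate
27 | (2E,6E,10E)-11-iodo-2,6,10-trimethylundeca-2,6,10-trien-1-ol | I/C=C(\C)CC/C=C(\C)CC/C=C(\C)CO | intermediate
28 | (2E,6E,10E)-11-iodo-2,6,10-trimethylundeca-2,6,10-trienal | I/C=C(\C)CC/C=C(\C)CC/C=C(\C)C=O | intermediate
29 | (1E,5E,9E)-1-iodo-2,6,10-trimethyldodeca-1,5,9,11-tetraene | I/C=C(\C)CC/C=C(\C)CC/C=C(\C)C=C | intermediate
30 | 9-{2-[(2S)-2,7,8-trimethyl-6-(triisopropylsilyloxy)chroman-2-yl]ethyl}-9-borabicyclo[3.3.1]nonane | C1CCC2CCCC1B2CC[C@@]1(C)CCc2cc(O[Si](C(C)C)(C(C)C)C(C)C)c(C)c(C)c2O1 | intermediate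
31 | (2S)-2,7,8-trimethyl-2-[(3E,7E,11E)-4,8,12-trimethyltetradeca-3,7,11,13-tetraen-1-yl]-6-(triisopropylsilyloxy)chroman | C=C/C(C)=C/CC/C(C)=C/CC/C(C)=C/CC[C@@]1(C)CCc2cc(O[Si](C(C)C)(C(C)C)C(C)C)c(C)c(C)c2O1 | intermediate
32 | 9-{(3E,7E,11E)-3,7,11-trimethyl-14-[(2S)-2,7,8-trimethyl-6-(triisopropylsilyloxy)chroman-2-yl]tetradeca-3,7,11-trien-1-yl}-9-borabicyclo[3.3.1]nonane | C1CCC2CCCC1B2CC/C(C)=C/CC/C(C)=C/CC/C(C)=C/CC[C@@]1(C)CCc2cc(O[Si](C(C)C)(C(C)C)C(C)C)c(C)c(C)c2O1 | intermediate
33 | (2S)-2-[(3E,7E,11E,15E,19E,22E,24S,27E)-24-hydroxy-4,8,12,16,20,24,28,32-octamethyltritriaconta-3,7,11,15,19,22,27,31-octaen-1-yl]-2,7,8-trimethyl-6-(triisopropylsilyloxy)chroman | CC(C)=CCC/C(C)=C/CC[C@](C)(O)/C=C/C/C(C)=C/CC/C(C)=C/CC/C(C)=C/CC/C(C)=C/CC/C(C)=C/CC[C@@]1(C)CCc2cc(O[Si](C(C)C)(C(C)C)C(C)C)c(C)c(C)c2O1 | intermediate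
34 | (2S)-2-[(3E,7E,11E,15E,19E,22E,24S,27E)-24-hydroxy-4,8,12,16,20,24,28,32-octamethyltritriaconta-3,7,11,15,19,22,27,31-octaen-1-yl]-2,7,8-trimethylchroman-6-ol | CC(C)=CCC/C(C)=C/CC[C@](C)(O)/C=C/C/C(C)=C/CC/C(C)=C/CC/C(C)=C/CC/C(C)=C/CC/C(C)=C/CC[C@@]1(C)CCc2cc(O)c(C)c(C)c2O1 | target

**Step count and risks**

Total step count: 20.
Longest linear sequence: 8 steps (4, 5, 6, 7, 8, 9, 19, 20).

Steps most likely to fail:

1. Step 19. The hydroboration at the diene terminus may be incomplete or unselective, or alkyl transfer from boron to palladium may be too slow to outrun protodeboronation and β-hydride elimination. Fallback: setting out from 31, hydroboration with 9-BBN and oxidative work-up (NaOH, H2O2) should give the purifiable homoallylic alcohol F1. I2, PPh3 and imidazole convert it into the primary iodide F2. Iodine–lithium exchange (t-BuLi, Et2O, −78 °C) and ZnCl2 give the alkylzinc chloride F3, which is used at once in a Negishi alkenyl–alkyl coupling with 14 (Pd(PPh3)4, THF, rt, excess F3 to allow for the free hydroxyl), coming back to the route at 33.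

2. Step 13. The oxypalladation of the E/Z alkene mixture may show insufficient or reversed facial selectivity, or turnover may be slow with the electron-rich phenol. Fallback: setting out from 20, the same ring closure without chiral ligand (Pd(OCOCF3)2, pyridine, O2, toluene, 80 °C) should give the racemic 2-vinylchroman F4. Preparative chromatography on a cellulose tris(3,5-dimethylphenylcarbamate) phase separates the antipodes; the R enantiomer is 21, where the route is rejoined, and the S enantiomer F5 is set aside.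

3. Step 9. Hydride attack on the alkenyl iodide (hydrodeiodination) may compete with a sluggish hydroalumination of the hindered tertiary propargylic alkoxide. Fallback: setting out from 13, ruthenium-catalysed trans-hydrosilylation ([Cp*Ru(MeCN)3]PF6, (EtO)3SiH, CH2Cl2, 0 °C) should give the (Z)-alkenylsilane F6. Protodesilylation with retention (Bu4NF, CuI, THF) should then give the E-alkene, coming back to the route at 14.

Further compounds
F1 | step 19 | (3E,7E,11E)-3,7,11-trimethyl-14-[(2S)-2,7,8-trimethyl-6-(triisopropylsilyloxy)chroman-2-yl]tetradeca-3,7,11-trien-1-ol | OCC/C(C)=C/CC/C(C)=C/CC/C(C)=C/CC[C@@]1(C)CCc2cc(O[Si](C(C)C)(C(C)C)C(C)C)c(C)c(C)c2O1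
F2 | step 19 | (2S)-2-[(3E,7E,11E)-14-iodo-4,8,12-trimethyltetradeca-3,7,11-trien-1-yl]-2,7,8-trimethyl-6-(triisopropylsilyloxy)chroman | ICC/C(C)=C/CC/C(C)=C/CC/C(C)=C/CC[C@@]1(C)CCc2cc(O[Si](C(C)C)(C(C)C)C(C)C)c(C)c(C)c2O1
F3 | step 19 | chloro{(3E,7E,11E)-3,7,11-trimethyl-14-[(2S)-2,7,8-trimethyl-6-(triisopropylsilyloxy)chroman-2-yl]tetradeca-3,7,11-trien-1-yl}zinc | Cl[Zn]CC/C(C)=C/CC/C(C)=C/CC/C(C)=C/CC[C@@]1(C)CCc2cc(O[Si](C(C)C)(C(C)C)C(C)C)c(C)c(C)c2O1
F4 | step 13 | rac-2-ethenyl-2,7,8-trimethyl-6-(triisopropylsilyloxy)chroman | C=CC1(C)CCc2cc(O[Si](C(C)C)(C(C)C)C(C)C)c(C)c(C)c2O1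
F5 | step 13 | (2S)-2-ethenyl-2,7,8-trimethyl-6-(triisopropylsilyloxy)chroman | C=C[C@]1(C)CCc2cc(O[Si](C(C)C)(C(C)C)C(C)C)c(C)c(C)c2O1
F6 | step 9 | (1E,5E,8Z,10S,13E)-1-iodo-2,6,10,14,18-pentamethyl-8-(triethoxysilyl)nonadeca-1,5,8,13,17-pentaen-10-ol | CC(C)=CCC/C(C)=C/CC[C@](C)(O)/C=C(\[Si](OCC)(OCC)OCC)C/C(C)=C/CC/C(C)=C/I
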